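**Retrosynthetic overview**
1. Target 22 is made up of epicatechin gallate (units 1 and 2) and catechin (unit 3), flavan numbering throughout; it is released from 21 by one global hydrogenolysis (19 benzyl ethers, 4 blocking bromines).
2. Key disconnection: ring C of unit 1 is opened across O1–C2 and C3–C4 (retro oxa-[4+2]) to ortho-quinone methide 20 and (Z)-enol gallate 19, which delivers C2, C3, ring B and the galloyl ester in one piece.
3. Enabling feature: C4 of unit 1 is a doubly benzylic methine between C4a of phloroglucinol ring A (whose ortho oxygen is O1) and C6 of ring A of unit 2, and C2 carries the para-oxygenated ring B; ring C (O1–C2–C3–C4–C4a–C8a) therefore maps onto a quinone methide diene plus a styrene-polarised enol ester.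
4. Benzhydrol 16 (precursor of 20) comes from aryl iodide 11 and salicylaldehyde 14; 11 comes from Lewis acid 4β→8 coupling of the C4-activated 6-iodo-8-bromo epicatechin gallate 7 with benzylated catechin 9, then bromination.
5. Ring order: all rings of units 2 and 3 come intact from (−)-epicatechin and (+)-catechin; ring C of unit 1 is the only ring built, and it is built last.

Key step: step 14

Assumption: the route is written for the phosphoramide enantiomer that opens the face of 20 leading to the 4β series; induction is catalyst-controlled (the existing centres are remote).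

**Route**

Step 1
Reactants: 1 (−)-epicatechin
Product: 2 5,7,3',4'-tetra-O-benzyl-(−)-epicatechin
Conditions: BnBr (4.4 equiv), K2CO3, DMF, 0 °C → rt
Reagents that add atoms: benzyl bromide, BrCc1ccccc1
Why: Williamson etherification with a weak base alkylates only the four phenols (K2CO3 does not deprotonate the secondary 3-OH), and no stereocentre is touched.

Step 2
Reactants: 2 5,7,3',4'-tetra-O-benzyl-(−)-epicatechin
Product: 3 4β-(2-ethoxyethoxy)-5,7,3',4'-tetra-O-benzyl-(−)-epicatechin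
Conditions: DDQ (2 equiv), 2-ethoxyethanol (5 equiv), CH2Cl2, rt
Reagents that add atoms: 2-ethoxyethanol, CCOCCO
Why: DDQ abstracts hydride from benzylic C4 (oxidative benzylic etherification of benzylated flavan-3-ols) and the alcohol adds to the ring A-stabilised cation anti to the axial 3-OH, which sets the temporary 3,4-trans (4β) centre.

Step 3
Reactants: 3 4β-(2-ethoxyethoxy)-5,7,3',4'-tetra-O-benzyl-(−)-epicatechin
Product: 4 8-bromo-4β-(2-ethoxyethoxy)-5,7,3',4'-tetra-O-benzyl-(−)-epicatechin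
Conditions: NBS (1.0 equiv), CH2Cl2, −78 → 0 °C
Reagents that add atoms: N-bromosuccinimide, O=C1CCC(=O)N1Br
Why: electrophilic aromatic bromination goes to C8, the more accessible free position of ring A (C6 lies between two benzyloxy groups, one buttressed by the C4 substituent), as is usual for benzylated flavan-3-ols.

Step 4
Reactants: 4 8-bromo-4β-(2-ethoxyethoxy)-5,7,3',4'-tetra-O-benzyl-(−)-epicatechin
Product: 5 8-bromo-6-iodo-4β-(2-ethoxyethoxy)-5,7,3',4'-tetra-O-benzyl-(−)-epicatechin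
Conditions: NIS (1.3 equiv), MeCN/CH2Cl2, 0 °C → rt, dark
Reagents that add atoms: N-iodosuccinimide, O=C1CCC(=O)N1I
Why: electrophilic aromatic iodination of the last free, still phloroglucinol-type position C6; no acid is added, so the C4 ether should survive.

Step 5
Reactants: 5 8-bromo-6-iodo-4β-(2-ethoxyethoxy)-5,7,3',4'-tetra-O-benzyl-(−)-epicatechin; 6 3,4,5-tris(benzyloxy)benzoic acid
Product: 7 8-bromo-6-iodo-4β-(2-ethoxyethoxy)-5,7,3',4'-tetra-O-benzyl-(−)-epicatechin 3-O-[3,4,5-tris(benzyloxy)benzoate]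
Conditions: DCC, DMAP (cat.), CH2Cl2, rt
Reagents that add atoms: none
Why: Steglich esterification acylates the 3-OH on oxygen, so C3 keeps its configuration, and the neutral conditions spare the C4 ether.

Step 6
Reactants: 8 (+)-catechin
Product: 9 3,5,7,3',4'-penta-O-benzyl-(+)-catechin
Conditions: NaH (6 equiv), BnBr (5.5 equiv), DMF, −10 °C → rt
Reagents that add atoms: benzyl bromide, BrCc1ccccc1
Why: Williamson etherification of all five hydroxyl groups (NaH also deprotonates the 3-OH); the O3 benzyl ether keeps this alcohol silent in the organomagnesium step and leaves with the others at the end.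

Step 7
Reactants: 7 8-bromo-6-iodo-4β-(2-ethoxyethoxy)-5,7,3',4'-tetra-O-benzyl-(−)-epicatechin 3-O-[3,4,5-tris(benzyloxy)benzoate]; 9 3,5,7,3',4'-penta-O-benzyl-(+)-catechin
Product: 10 protected dimer [8-bromo-6-iodo-tetra-O-benzyl-3-O-(tri-O-benzylgalloyl)epicatechin]-(4β→8)-[penta-O-benzylcatechin]
Conditions: 9 (2 equiv), TMSOTf (0.2 equiv), 4 Å MS, CH2Cl2, −78 → −40 °C; Et3N quench
Reagents that add atoms: none
Why: Lewis acid ionisation of the C4 ether gives the flavan-4-yl cation, which is arylated by C8 of 9 (Friedel–Crafts-type interflavan coupling) anti to the participating 3-O-galloyl group, setting C4 of unit 2 as 4β; the two halogens make self-condensation of 7 impossible.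

Step 8
Reactants: 10 protected dimer
Product: 11 protected dimer brominated at C6 of unit 3
Conditions: NBS (1.05 equiv), CH2Cl2, −40 → 0 °C
Reagents that add atoms: N-bromosuccinimide, O=C1CCC(=O)N1Br
Why: electrophilic aromatic bromination at the only free phloroglucinol-type carbon left in 10, which removes the last arene nucleophile that could intercept the quinone methide later.

Step 9
Reactants: 12 2,4,6-trihydroxybenzaldehyde
Product: 13 2,4-bis(benzyloxy)-6-hydroxybenzaldehyde
Conditions: BnBr (2.05 equiv), K2CO3 (2 equiv), DMF, rt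
Reagents that add atoms: benzyl bromide, BrCc1ccccc1
Why: Williamson etherification; the 4-OH and one ortho-OH react, while the remaining ortho-OH is held in a hydrogen bond to the formyl group and stays free.

Step 10
Reactants: 13 2,4-bis(benzyloxy)-6-hydroxybenzaldehyde
Product: 14 2,4-bis(benzyloxy)-3,5-dibromo-6-hydroxybenzaldehyde
Conditions: NBS (2.1 equiv), CH2Cl2, 0 °C → rt
Reagents that add atoms: N-bromosuccinimide, O=C1CCC(=O)N1Br
Why: twofold electrophilic aromatic bromination of the two free ring positions, each ortho/para to three oxygens; the bromines block later Friedel–Crafts reactions of ring A of unit 1 and make the quinone methide more electrophilic.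

Step 11
Reactants: 11 protected dimer brominated at C6 of unit 3; 14 2,4-bis(benzyloxy)-3,5-dibromo-6-hydroxybenzaldehyde
Product: 16 benzhydrol [3,5-dibromo-2-hydroxy-4,6-bis(benzyloxy)phenyl](C6 of unit 2 of the dimer)methanol as both carbinol epimers, via arylmagnesium chloride 15 (not isolated)
Conditions: 11, i-PrMgCl·LiCl (1.1 equiv), THF, −30 °C; then 14 (pre-treated with i-PrMgCl·LiCl, 1.0 equiv, THF, −78 °C), −30 → 0 °C; aq NH4Cl; Et3N-deactivated silica
Reagents that add atoms: none
Why: iodine–magnesium exchange is selective for the carbon–iodine bond over the carbon–bromine bonds and tolerates the hindered ester at low temperature, and the arylmagnesium adds 1,2 to the chelated magnesium salicylaldehyde phenoxide; the new carbinol centre forms as a mixture, which does not matter because it is planarised in step 14.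

Step 12
Reactants: 17 3,4-bis(benzyloxy)benzaldehyde
Product: 18 1,2-bis(benzyloxy)-4-ethynylbenzene
Conditions: Ohira–Bestmann reagent, K2CO3, MeOH/THF, rt
Reagents that add atoms: dimethyl (1-diazo-2-oxopropyl)phosphonate, COP(=O)(OC)C(=[N+]=[N-])C(C)=O
Why: Seyferth–Gilbert homologation in its Ohira–Bestmann form converts the aldehyde into the terminal alkyne under mild base.

Step 13
Reactants: 18 1,2-bis(benzyloxy)-4-ethynylbenzene; 6 3,4,5-tris(benzyloxy)benzoic acid
Product: 19 (Z)-2-[3,4-bis(benzyloxy)phenyl]ethenyl 3,4,5-tris(benzyloxy)benzoate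
Conditions: Ru(η3-2-methylallyl)2(dppb) (2 mol%; dppb = Ph2P(CH2)4PPh2), toluene, 65 °C
Reagents that add atoms: none
Why: ruthenium-catalysed anti-Markovnikov addition of a carboxylic acid to a terminal alkyne through a ruthenium vinylidene, a reaction type known to give (Z)-enol esters from arylacetylenes; the alkene geometry that later becomes the 2,3-cis relation is set here.

Step 14
Reactants: 16 benzhydrol; 19 (Z)-2-[3,4-bis(benzyloxy)phenyl]ethenyl 3,4,5-tris(benzyloxy)benzoate
Product: 21 protected trimer (nonadeca-O-benzyl tetrabromo derivative of the target), via ortho-quinone methide 20 (not isolated)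
Conditions: 19 (3 equiv), 3,3'-bis(2,4,6-triisopropylphenyl)-1,1'-binaphthyl-2,2'-diyl N-triflylphosphoramide (10 mol%, using the enantiomer that gives 21), 5 Å MS, CH2Cl2, −40 → 0 °C
Reagents that add atoms: none
Why: Proposed new method: the phosphoramide ionises the doubly benzylic carbinol of 16 to the hydrogen-bonded ortho-quinone methide 20, whose methide carbon (future C4) is attacked by the oxygen-bearing alkene carbon of 19 (future C3) while the quinone oxygen (future O1) closes on the developing 4-benzyloxybenzylic carbon (future C2) in an asynchronous inverse-electron-demand oxa-[4+2] cycloaddition; a β-acyloxystyrene has not been used as the 2π partner, and the reasoning is that its HOMO is still that of a para-alkoxystyrene, with the acyloxy group a spectator on the nucleophilic carbon. The closest known reaction type is the chiral Brønsted acid-catalysed [4+2] cycloaddition of ortho-quinone methides, generated from ortho-hydroxybenzhydrols, with styrenes to give 2,4-diarylchromans. Ring C of unit 1 is the only ring closed, as the six-membered ring of the [4+2] (C–C bond first, C–O bond second, without a free intermediate). The 2,3-cis relation follows from suprafacial addition to the (Z)-alkene; the 3,4-trans relation from the exo, chair-like topology in which peri strain against the 5-benzyloxy group forces the C4 aryl group pseudo-axial and the galloyloxy group at C3 takes the opposite axial site while ring B stays equatorial; the absolute configuration of C2, C3 and C4 comes from the face of 20 left open in the chiral ion pair, the centres of units 2 and 3 being too remote to interfere. The step needs styrene-type regiochemistry (secured by the para-benzyloxy group of ring B), alkene attack in preference to arene Friedel–Crafts attack (secured by bromine at every free phloroglucinol position of 16 and of the product), ring closure through the single free phenol of ring A of unit 1, and exo over endo approach (secured by the 5-benzyloxy group and the cis-disubstituted alkene).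

Step 15
Reactants: 21 protected trimer
Product: 22 target
Conditions: H2 (1 atm), Pd(OH)2/C, Et3N (4.4 equiv), THF/MeOH/H2O, rt; Sephadex LH-20
Reagents that add atoms: none
Why: hydrogenolysis cleaves the nineteen benzyl ethers and the four aryl carbon–bromine bonds (Et3N takes up HBr so the acid-labile interflavan bonds are not exposed to it), while the esters and all eight stereocentres are untouched.

**Compound list**

1 | (−)-epicatechin | O[C@@H]1Cc2c(O)cc(O)cc2O[C@@H]1c1ccc(O)c(O)c1 | starting material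
2 | 5,7,3',4'-tetra-O-benzyl-(−)-epicatechin | c1c(OCc3ccccc3)cc2c(c1OCc3ccccc3)C[C@@H](O)[C@@H](c1ccc(OCc3ccccc3)c(OCc3ccccc3)c1)O2 | intermediate
3 | 4β-(2-ethoxyethoxy)-5,7,3',4'-tetra-O-benzyl-(−)-epicatechin (2,3-cis-3,4-trans) | c1c(OCc3ccccc3)cc2c(c1OCc3ccccc3)[C@H](OCCOCC)[C@@H](O)[C@@H](c1ccc(OCc3ccccc3)c(OCc3ccccc3)c1)O2 | intermediate
4 | 8-bromo derivative of 3 | c1c(OCc3ccccc3)c(Br)c2c(c1OCc3ccccc3)[C@H](OCCOCC)[C@@H](O)[C@@H](c1ccc(OCc3ccccc3)c(OCc3ccccc3)c1)O2 | intermediate
5 | 8-bromo-6-iodo derivative of 3 | Ic1c(OCc3ccccc3)c(Br)c2c(c1OCc3ccccc3)[C@H](OCCOCC)[C@@H](O)[C@@H](c1ccc(OCc3ccccc3)c(OCc3ccccc3)c1)O2 | intermediate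
6 | 3,4,5-tris(benzyloxy)benzoic acid | OC(=O)c1cc(OCc2ccccc2)c(OCc2ccccc2)c(OCc2ccccc2)c1 | starting material
7 | 8-bromo-6-iodo-4β-(2-ethoxyethoxy)-5,7,3',4'-tetra-O-benzyl-(−)-epicatechin 3-O-[3,4,5-tris(benzyloxy)benzoate] | Ic1c(OCc3ccccc3)c(Br)c2c(c1OCc3ccccc3)[C@H](OCCOCC)[C@@H](OC(=O)c1cc(OCc3ccccc3)c(OCc3ccccc3)c(OCc3ccccc3)c1)[C@@H](c1ccc(OCc3ccccc3)c(OCc3ccccc3)c1)O2 | intermediate
8 | (+)-catechin | O[C@H]1Cc2c(O)cc(O)cc2O[C@@H]1c1ccc(O)c(O)c1 | starting material
9 | 3,5,7,3',4'-penta-O-benzyl-(+)-catechin | c1c(OCc3ccccc3)cc(OCc3ccccc3)c2c1O[C@H](c1ccc(OCc3ccccc3)c(OCc3ccccc3)c1)[C@@H](OCc1ccccc1)C2 | intermediate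
10 | protected dimer: 8-bromo-6-iodo-tetra-O-benzyl-3-O-(tri-O-benzylgalloyl)epicatechin-(4β→8)-penta-O-benzylcatechin | Ic1c(OCc3ccccc3)c(Br)c2c(c1OCc3ccccc3)[C@H](c4c(OCc3ccccc3)cc(OCc3ccccc3)c5c4O[C@H](c6ccc(OCc3ccccc3)c(OCc3ccccc3)c6)[C@@H](OCc3ccccc3)C5)[C@@H](OC(=O)c6cc(OCc3ccccc3)c(OCc3ccccc3)c(OCc3ccccc3)c6)[C@@H](c6ccc(OCc3ccccc3)c(OCc3ccccc3)c6)O2 | intermediate
11 | dimer 10 with bromine at C6 of unit 3 | Ic1c(OCc3ccccc3)c(Br)c2c(c1OCc3ccccc3)[C@H](c4c(OCc3ccccc3)c(Br)c(OCc3ccccc3)c5c4O[C@H](c6ccc(OCc3ccccc3)c(OCc3ccccc3)c6)[C@@H](OCc3ccccc3)C5)[C@@H](OC(=O)c6cc(OCc3ccccc3)c(OCc3ccccc3)c(OCc3ccccc3)c6)[C@@H](c6ccc(OCc3ccccc3)c(OCc3ccccc3)c6)O2 | intermediate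
12 | 2,4,6-trihydroxybenzaldehyde | O=Cc1c(O)cc(O)cc1O | starting material
13 | 2,4-bis(benzyloxy)-6-hydroxybenzaldehyde | O=Cc1c(O)cc(OCc2ccccc2)cc1OCc1ccccc1 | intermediate
14 | 2,4-bis(benzyloxy)-3,5-dibromo-6-hydroxybenzaldehyde | O=Cc1c(O)c(Br)c(OCc2ccccc2)c(Br)c1OCc1ccccc1 | intermediate
15 | arylmagnesium chloride of 11 (magnesium at C6 of unit 2) | Cl[Mg]c1c(OCc3ccccc3)c(Br)c2c(c1OCc3ccccc3)[C@H](c4c(OCc3ccccc3)c(Br)c(OCc3ccccc3)c5c4O[C@H](c6ccc(OCc3ccccc3)c(OCc3ccccc3)c6)[C@@H](OCc3ccccc3)C5)[C@@H](OC(=O)c6cc(OCc3ccccc3)c(OCc3ccccc3)c(OCc3ccccc3)c6)[C@@H](c6ccc(OCc3ccccc3)c(OCc3ccccc3)c6)O2 | intermediate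
16 | benzhydrol: [3,5-dibromo-2-hydroxy-4,6-bis(benzyloxy)phenyl](C6 of unit 2)methanol, both carbinol epimers | OC(c1c(O)c(Br)c(OCc3ccccc3)c(Br)c1OCc3ccccc3)c1c(OCc3ccccc3)c(Br)c2c(c1OCc3ccccc3)[C@H](c4c(OCc3ccccc3)c(Br)c(OCc3ccccc3)c5c4O[C@H](c6ccc(OCc3ccccc3)c(OCc3ccccc3)c6)[C@@H](OCc3ccccc3)C5)[C@@H](OC(=O)c6cc(OCc3ccccc3)c(OCc3ccccc3)c(OCc3ccccc3)c6)[C@@H](c6ccc(OCc3ccccc3)c(OCc3ccccc3)c6)O2 | intermediate
17 | 3,4-bis(benzyloxy)benzaldehyde | O=Cc1ccc(OCc2ccccc2)c(OCc2ccccc2)c1 | starting material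
18 | 1,2-bis(benzyloxy)-4-ethynylbenzene | C#Cc1ccc(OCc2ccccc2)c(OCc2ccccc2)c1 | intermediate
19 | (Z)-2-[3,4-bis(benzyloxy)phenyl]ethenyl 3,4,5-tris(benzyloxy)benzoate | O=C(O/C=C\c1ccc(OCc2ccccc2)c(OCc2ccccc2)c1)c1cc(OCc2ccccc2)c(OCc2ccccc2)c(OCc2ccccc2)c1 | intermediate
20 | ortho-quinone methide from 16 (methide geometry not fixed) | O=C1C(Br)=C(OCc3ccccc3)C(Br)=C(OCc3ccccc3)C1=Cc1c(OCc3ccccc3)c(Br)c2c(c1OCc3ccccc3)[C@H](c4c(OCc3ccccc3)c(Br)c(OCc3ccccc3)c5c4O[C@H](c6ccc(OCc3ccccc3)c(OCc3ccccc3)c6)[C@@H](OCc3ccccc3)C5)[C@@H](OC(=O)c6cc(OCc3ccccc3)c(OCc3ccccc3)c(OCc3ccccc3)c6)[C@@H](c6ccc(OCc3ccccc3)c(OCc3ccccc3)c6)O2 | intermediate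
21 | protected trimer: target with 19 O-benzyl groups and bromine at C6 and C8 of unit 1, C8 of unit 2 and C6 of unit 3 | O=C(O[C@@H]1[C@@H](c2c(OCc9ccccc9)c(Br)c3c(c2OCc9ccccc9)[C@H](c2c(OCc9ccccc9)c(Br)c(OCc9ccccc9)c4c2O[C@H](c2ccc(OCc9ccccc9)c(OCc9ccccc9)c2)[C@@H](OCc9ccccc9)C4)[C@@H](OC(=O)c2cc(OCc9ccccc9)c(OCc9ccccc9)c(OCc9ccccc9)c2)[C@@H](c2ccc(OCc9ccccc9)c(OCc9ccccc9)c2)O3)c2c(OCc9ccccc9)c(Br)c(OCc9ccccc9)c(Br)c2O[C@@H]1c1ccc(OCc9ccccc9)c(OCc9ccccc9)c1)c1cc(OCc9ccccc9)c(OCc9ccccc9)c(OCc9ccccc9)c1 | intermediate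
22 | target | O=C(O[C@@H]1[C@@H](c2c(O)cc3c(c2O)[C@H](c2c(O)cc(O)c4c2O[C@H](c2ccc(O)c(O)c2)[C@@H](O)C4)[C@@H](OC(=O)c2cc(O)c(O)c(O)c2)[C@@H](c2ccc(O)c(O)c2)O3)c2c(O)cc(O)cc2O[C@@H]1c1ccc(O)c(O)c1)c1cc(O)c(O)c(O)c1 | target

**Step count and risks**

Total step count: 15. Longest linear sequence: 10 steps (1, 2, 3, 4, 5, 7, 8, 11, 14, 15).

Step 14 (most likely to fail). The cycloaddition may take the enol-ester regiochemistry instead of the styrene one, or give endo or mixed facial selectivity. It may also be outrun by acid-induced Z/E isomerisation of 19 or by self-condensation of 20. Fallback with known chemistry: ring C of unit 1 is not built but taken from (−)-epicatechin, and the 4β→6 bond is made by the classical Lewis acid coupling. The fallback sets out from 11, whose iodine is exchanged for magnesium (i-PrMgCl·LiCl, THF, −30 °C) and replaced by hydrogen on MeOH quench to give the C6–H dimer F1. In parallel, 4 is brominated once more (NBS, CH2Cl2) to the 6,8-dibromide F2, which is esterified with 6 (DCC, DMAP) to the gallate F3. TMSOTf-promoted coupling of F3 with F1 (CH2Cl2, −78 → −20 °C) then gives 21, where the route is rejoined. In that coupling C8 of unit 2 is blocked by bromine so that C6 must react, and the 3-O-galloyl group directs 4β attack.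

Step 11. The iodine–magnesium exchange on the electron-rich, doubly ortho-substituted iodide may stay incomplete, the organomagnesium may attack the gallate ester, or its addition to the hindered aldehyde may stall. Fallback with reversed polarity, so that the dimer is the electrophile and no organomagnesium is made on it: the fallback sets out from 11. Pd(PPh3)4-catalysed formylation (CO, Bu3SnH, toluene, 50 °C; the carbon–iodine bond reacts before the carbon–bromine bonds) gives the dimer 6-carbaldehyde F4. The bromomagnesium phenoxide of commercial 3,5-bis(benzyloxy)phenol (EtMgBr, Et2O/toluene) adds to F4 through its ortho carbon (chelation-controlled ortho-hydroxyalkylation of magnesium phenoxides) to give the bromine-free benzhydrol F5. NBS (2 equiv, 2,6-lutidine, CH2Cl2, −78 °C) brominates the two free positions of the new phenol ring and returns 16.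

Step 7. The two halogens may slow ionisation at C4, and the iodine-flanked 5-benzyloxy group may hinder the approach of 9, so that the cation is lost to elimination or hydrolysis. Fallback that halogenates after, not before, the interflavan bond is made: it sets out from 3, which is esterified with 6 (DCC, DMAP) to the halogen-free gallate F6. TMSOTf coupling with excess 9 (3 equiv, CH2Cl2, −78 °C) gives the halogen-free dimer F7. NBS (2 equiv) should brominate the two most accessible phloroglucinol positions, C8 of unit 2 and C6 of unit 3, to give the dibromide F1 described above. NIS then iodinates the last free position, C6 of unit 2, and returns 11.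

**Further compounds**

F1 | step 14 | dimer 11 with hydrogen in place of iodine at C6 of unit 2 | c1c(OCc3ccccc3)c(Br)c2c(c1OCc3ccccc3)[C@H](c4c(OCc3ccccc3)c(Br)c(OCc3ccccc3)c5c4O[C@H](c6ccc(OCc3ccccc3)c(OCc3ccccc3)c6)[C@@H](OCc3ccccc3)C5)[C@@H](OC(=O)c6cc(OCc3ccccc3)c(OCc3ccccc3)c(OCc3ccccc3)c6)[C@@H](c6ccc(OCc3ccccc3)c(OCc3ccccc3)c6)O2
F2 | step 14 | 6,8-dibromo-4β-(2-ethoxyethoxy)-5,7,3',4'-tetra-O-benzyl-(−)-epicatechin | Brc1c(OCc3ccccc3)c(Br)c2c(c1OCc3ccccc3)[C@H](OCCOCC)[C@@H](O)[C@@H](c1ccc(OCc3ccccc3)c(OCc3ccccc3)c1)O2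
F3 | step 14 | 3-O-[3,4,5-tris(benzyloxy)benzoate] of F2 | Brc1c(OCc3ccccc3)c(Br)c2c(c1OCc3ccccc3)[C@H](OCCOCC)[C@@H](OC(=O)c1cc(OCc3ccccc3)c(OCc3ccccc3)c(OCc3ccccc3)c1)[C@@H](c1ccc(OCc3ccccc3)c(OCc3ccccc3)c1)O2
F4 | step 11 | dimer 11 with a formyl group in place of iodine at C6 of unit 2 | O=Cc1c(OCc3ccccc3)c(Br)c2c(c1OCc3ccccc3)[C@H](c4c(OCc3ccccc3)c(Br)c(OCc3ccccc3)c5c4O[C@H](c6ccc(OCc3ccccc3)c(OCc3ccccc3)c6)[C@@H](OCc3ccccc3)C5)[C@@H](OC(=O)c6cc(OCc3ccccc3)c(OCc3ccccc3)c(OCc3ccccc3)c6)[C@@H](c6ccc(OCc3ccccc3)c(OCc3ccccc3)c6)O2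
F5 | step 11 | benzhydrol 16 without the two bromines on the phenol ring, both carbinol epimers | OC(c1c(O)cc(OCc3ccccc3)cc1OCc3ccccc3)c1c(OCc3ccccc3)c(Br)c2c(c1OCc3ccccc3)[C@H](c4c(OCc3ccccc3)c(Br)c(OCc3ccccc3)c5c4O[C@H](c6ccc(OCc3ccccc3)c(OCc3ccccc3)c6)[C@@H](OCc3ccccc3)C5)[C@@H](OC(=O)c6cc(OCc3ccccc3)c(OCc3ccccc3)c(OCc3ccccc3)c6)[C@@H](c6ccc(OCc3ccccc3)c(OCc3ccccc3)c6)O2
F6 | step 7 | 4β-(2-ethoxyethoxy)-5,7,3',4'-tetra-O-benzyl-(−)-epicatechin 3-O-[3,4,5-tris(benzyloxy)benzoate] | c1c(OCc3ccccc3)cc2c(c1OCc3ccccc3)[C@H](OCCOCC)[C@@H](OC(=O)c1cc(OCc3ccccc3)c(OCc3ccccc3)c(OCc3ccccc3)c1)[C@@H](c1ccc(OCc3ccccc3)c(OCc3ccccc3)c1)O2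
F7 | step 7 | halogen-free protected dimer: tetra-O-benzyl-3-O-(tri-O-benzylgalloyl)epicatechin-(4β→8)-penta-O-benzylcatechin | c1c(OCc3ccccc3)cc2c(c1OCc3ccccc3)[C@H](c4c(OCc3ccccc3)cc(OCc3ccccc3)c5c4O[C@H](c6ccc(OCc3ccccc3)c(OCc3ccccc3)c6)[C@@H](OCc3ccccc3)C5)[C@@H](OC(=O)c6cc(OCc3ccccc3)c(OCc3ccccc3)c(OCc3ccccc3)c6)[C@@H](c6ccc(OCc3ccccc3)c(OCc3ccccc3)c6)O2
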